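**Strategy.** Ring B is disconnected at C6–C7 and C10–C11: a catalytic asymmetric Robinson spiroannulation that, in one operation, closes ring B, creates the spiro stereocentre C6 and leaves a C9 enone that later guides methyl to C9 and bromine to C10. The step exploits ring A (C1–C6), a ketoisophorone skeleton whose hindered carbonyl carbon is C6; one-carbon homologation makes C6–H both α-formyl and allylic to C1=C2. The precursor is this racemic C6-formyl ring A with the C3 carbonyl kept as its dioxolane, so that C6 rather than C2 is the donor carbon and the amine catalyst meets a single carbonyl group.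

Key step: step 4

Numbering: all spiro compounds carry the atom numbers of the target, ring A C1(Me)=C2–C3(O)–C4(Br)–C5(Me2)–C6(spiro) and ring B C6–C7–C8–C9(Me)=C10(Br)–C11; the names use these locants.

Assumption: the sense of induction of the amine–thiourea (step 4) and of the oxazaborolidine (step 9) is assigned from the usual transition-state models; both catalysts exist in either enantiomeric form, and the antipode would be used should the sense prove opposite.

**Step 1**
Reactants: 1 ketoisophorone (2,6,6-trimethylcyclohex-2-ene-1,4-dione)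
Product: 2 7,9,9-trimethyl-1,4-dioxaspiro[4.5]dec-6-en-8-one (ketoisophorone ethylene ketal at the unhindered carbonyl, the future C3)
Conditions: HOCH2CH2OH (1.1 equiv), p-TsOH (cat.), benzene, reflux, Dean–Stark
Reagents that add atoms: ethylene glycol, OCCO
Why: Acid-catalysed ketalisation should occur only at the unhindered carbonyl, because the other one (the future C6) is flanked by the gem-dimethyl carbon and the methyl-bearing alkene carbon and stays conjugated to the alkene.

**Step 2**
Reactants: 2 7,9,9-trimethyl-1,4-dioxaspiro[4.5]dec-6-en-8-one; 3 trimethylsulfonium iodide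
Product: 4 racemic 4,12,12-trimethyl-1,7,10-trioxadispiro[2.2.4^6.2^3]dodec-4-ene (the spiro-oxirane formed at the ketone carbon of 2)
Conditions: Me3S+ I−, KOtBu, DMSO–THF, 0 °C to rt
Reagents that add atoms: trimethylsulfonium iodide, C[S+](C)C.[I-]
Why: In this Corey–Chaykovsky epoxidation the small sulfonium methylide should add 1,2 to the hindered enone carbonyl and the betaine should close to the oxirane, whose racemic stereocentre is erased in step 4.

**Step 3**
Reactants: 4 racemic spiro-oxirane
Product: 5 racemic 7,9,9-trimethyl-1,4-dioxaspiro[4.5]dec-6-ene-8-carbaldehyde (the ethylene ketal of 2,6,6-trimethyl-4-oxocyclohex-2-ene-1-carbaldehyde)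
Conditions: BF3·OEt2 (0.3 equiv), CH2Cl2, −78 to −40 °C; Et3N
Reagents that add atoms: none
Why: In this Meinwald rearrangement the Lewis acid should open the oxirane at the tertiary allylic carbon and a 1,2-hydride shift from the oxirane CH2 should give the aldehyde, while the dioxolane should tolerate substoichiometric BF3 at low temperature.

**Step 4**
Reactants: 5 racemic 7,9,9-trimethyl-1,4-dioxaspiro[4.5]dec-6-ene-8-carbaldehyde; 6 methyl vinyl ketone
Product: 9 (6R)-3,3-(ethylenedioxy)-1,5,5-trimethylspiro[5.5]undeca-1,10-dien-9-one (the C3 ethylene ketal of the spiro dienedione), via Michael adduct keto aldehyde 7 (not isolated), via β-hydroxy ketone 8 (not isolated)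
Conditions: 6 (3 equiv), 1-[(1R,2R)-2-aminocyclohexyl]-3-[3,5-bis(trifluoromethyl)phenyl]thiourea (20 mol %), PhCO2H (20 mol %), toluene, 40 °C; then KOH, MeOH, 0 °C to rt
Reagents that add atoms: methyl vinyl ketone, CC(=O)C=C
Why: Proposed new method: the primary amine condenses with the formyl group, the only carbonyl of 5, and the labile C6 stereocentre vanishes in the transoid dienamine N–CH=C6–C1=C2, so both enantiomers of 5 converge; the thiourea binds MVK beside the nitrogen, C6 adds to its terminal carbon (C6–C7), hydrolysis releases 7, and hydroxide then condenses the methyl ketone carbon C10 with the non-enolisable aldehyde carbon C11. The closest known reaction type is the amine-catalysed enantioselective Michael addition of α,α-disubstituted aldehydes to vinyl ketones followed by aldol condensation to 4,4-disubstituted cyclohexenones (asymmetric Robinson annulation), not yet shown for an α-alkenyl α-tert-alkyl aldehyde of this congestion. Ring B closes in the 6-(enolendo)-exo-trig mode. C6 is controlled by the catalyst, which should hold the Z-dienamine (nitrogen turned away from the C5 gem-dimethyl group) and deliver the bound enone to one face. The step needs bond formation at C6 and not at the vinylogous carbon C2: the dioxolane at C3 leaves no ketone that would make C2 an enolate α-carbon or tie up the amine as a vinylogous amide, it flanks C2 with a quaternary carbon, and the transoid diene keeps C2 out of reach of the thiourea-bound acceptor.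

**Step 5**
Reactants: 9 (6R)-3,3-(ethylenedioxy)-1,5,5-trimethylspiro[5.5]undeca-1,10-dien-9-one
Product: 11 (6R)-10-bromo-3,3-(ethylenedioxy)-1,5,5-trimethylspiro[5.5]undec-1-en-9-one (both C10 epimers), via silyl enol ether 10 (not isolated)
Conditions: [(Ph3P)CuH]6 (5 mol %), PhMe2SiH (1.5 equiv), toluene, rt; then NBS, THF, −78 °C
Reagents that add atoms: N-bromosuccinimide, O=C1CCC(=O)N1Br
Why: Copper hydride catalysed 1,4-hydrosilylation should touch only the ring B enone and give the regiodefined silyl enol ether 10, whose bromination with NBS places bromine at C10 and not at C8; the C10 configuration is irrelevant because C10 becomes sp2 in step 7.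

**Step 6**
Reactants: 11 (6R)-10-bromo-3,3-(ethylenedioxy)-1,5,5-trimethylspiro[5.5]undec-1-en-9-one
Product: 12 (6R)-10-bromo-3,3-(ethylenedioxy)-1,5,5,9-tetramethylspiro[5.5]undec-1-en-9-ol (hydroxyl cis to bromine; both C10 epimers)
Conditions: MeMgBr, CeCl3 (anhydrous), THF, −78 °C; aq. NH4Cl at −78 °C
Reagents that add atoms: methylmagnesium bromide, C[Mg]Br
Why: Organocerium 1,2-addition to an α-bromo ketone should proceed without enolisation or halogen exchange, and attack anti to the C–Br bond (polar Felkin–Anh) should place the hydroxyl cis to bromine, which leaves the C10 hydrogen anti to the C–O bond.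

**Step 7**
Reactants: 12 (6R)-10-bromo-3,3-(ethylenedioxy)-1,5,5,9-tetramethylspiro[5.5]undec-1-en-9-ol
Product: 14 (6R)-10-bromo-1,5,5,9-tetramethylspiro[5.5]undeca-1,9-dien-3-one, via vinyl bromide ketal 13 (not isolated)
Conditions: SOCl2, pyridine, CH2Cl2, −20 to 0 °C; then 2 M aq. HCl, THF, rt
Reagents that add atoms: water, O
Why: Pyridine-mediated anti E2 elimination of the chlorosulfite should take the C10 hydrogen, which is antiperiplanar in the cis-bromohydrin, acidified by bromine and leads to the tetrasubstituted (Zaitsev) alkene, and the aqueous acid then hydrolyses the dioxolane to the conjugated ring A enone.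

**Step 8**
Reactants: 14 (6R)-10-bromo-1,5,5,9-tetramethylspiro[5.5]undeca-1,9-dien-3-one
Product: 16 (4S,6S)-4,10-dibromo-1,5,5,9-tetramethylspiro[5.5]undeca-1,9-dien-3-one, via silyl dienol ether 15 (not isolated)
Conditions: LDA, TMSCl, THF, −78 °C; then NBS, THF, −78 to 0 °C; chromatographic separation of the C4 epimers
Reagents that add atoms: N-bromosuccinimide, O=C1CCC(=O)N1Br
Why: Kinetic α′-deprotonation of the isophorone-type enone at C4 and bromination of the cross-conjugated silyl dienol ether with NBS should give the α′-bromo enone regioselectively; the remote spiro centre is expected to give little facial bias, so the (4S) epimer is isolated by chromatography and the other epimer is returned to 14 by debromination (Zn, AcOH).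

**Step 9**
Reactants: 16 (4S,6S)-4,10-dibromo-1,5,5,9-tetramethylspiro[5.5]undeca-1,9-dien-3-one
Product: 17 (3S,4S,6S)-4,10-dibromo-1,5,5,9-tetramethylspiro[5.5]undeca-1,9-dien-3-ol (target, CNP0268938.1)
Conditions: (R)-Me-CBS oxazaborolidine ((R)-1-methyl-3,3-diphenyltetrahydro-1H,3H-pyrrolo[1,2-c][1,3,2]oxazaborole, 1 equiv), catecholborane, toluene, −78 °C; MeOH, pH 7 buffer
Reagents that add atoms: none
Why: In this Corey–Bakshi–Shibata reduction the oxazaborolidine should bind the carbonyl anti to the bulky bromine-bearing neopentyl C4 side and deliver hydride to the face that gives the (3S) alcohol, trans to bromine, by reagent control, and the cold, non-basic work-up avoids epoxide formation.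

**Compound list**
1 | ketoisophorone (2,6,6-trimethylcyclohex-2-ene-1,4-dione) | CC1=CC(=O)CC(C)(C)C1=O | starting material
2 | 7,9,9-trimethyl-1,4-dioxaspiro[4.5]dec-6-en-8-one | CC1=CC2(OCCO2)CC(C)(C)C1=O | intermediate
3 | trimethylsulfonium iodide | C[S+](C)C.[I-] | starting material
4 | racemic 4,12,12-trimethyl-1,7,10-trioxadispiro[2.2.4^6.2^3]dodec-4-ene | CC1=CC2(OCCO2)CC(C)(C)C13CO3 | intermediate
5 | racemic 7,9,9-trimethyl-1,4-dioxaspiro[4.5]dec-6-ene-8-carbaldehyde | CC1=CC2(OCCO2)CC(C)(C)C1C=O | intermediate
6 | methyl vinyl ketone (but-3-en-2-one) | CC(=O)C=C | starting material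
7 | (8R)-7,9,9-trimethyl-8-(3-oxobutyl)-1,4-dioxaspiro[4.5]dec-6-ene-8-carbaldehyde | CC1=CC2(OCCO2)CC(C)(C)[C@]1(C=O)CCC(C)=O | intermediate
8 | (6R)-3,3-(ethylenedioxy)-11-hydroxy-1,5,5-trimethylspiro[5.5]undec-1-en-9-one (C11 epimers) | CC1=CC2(OCCO2)CC(C)(C)[C@]13CCC(=O)CC3O | intermediate
9 | (6R)-3,3-(ethylenedioxy)-1,5,5-trimethylspiro[5.5]undeca-1,10-dien-9-one | CC1=CC2(OCCO2)CC(C)(C)[C@]13CCC(=O)C=C3 | intermediate
10 | (6R)-9-[dimethyl(phenyl)silyloxy]-3,3-(ethylenedioxy)-1,5,5-trimethylspiro[5.5]undeca-1,9-diene | CC1=CC2(OCCO2)CC(C)(C)[C@]13CCC(O[Si](C)(C)c4ccccc4)=CC3 | intermediate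
11 | (6R)-10-bromo-3,3-(ethylenedioxy)-1,5,5-trimethylspiro[5.5]undec-1-en-9-one (C10 epimers) | CC1=CC2(OCCO2)CC(C)(C)[C@]13CCC(=O)C(Br)C3 | intermediate
12 | (6R)-10-bromo-3,3-(ethylenedioxy)-1,5,5,9-tetramethylspiro[5.5]undec-1-en-9-ol (OH cis to Br; C10 epimers) | CC1=CC2(OCCO2)CC(C)(C)[C@]13CCC(C)(O)C(Br)C3 | intermediate
13 | (6R)-10-bromo-3,3-(ethylenedioxy)-1,5,5,9-tetramethylspiro[5.5]undeca-1,9-diene | CC1=CC2(OCCO2)CC(C)(C)[C@]13CCC(C)=C(Br)C3 | intermediate
14 | (6R)-10-bromo-1,5,5,9-tetramethylspiro[5.5]undeca-1,9-dien-3-one | CC1=CC(=O)CC(C)(C)[C@]12CCC(C)=C(Br)C2 | intermediate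
15 | (6S)-10-bromo-1,5,5,9-tetramethyl-3-(trimethylsilyloxy)spiro[5.5]undeca-1,3,9-triene | CC1=CC(O[Si](C)(C)C)=CC(C)(C)[C@]12CCC(C)=C(Br)C2 | intermediate
16 | (4S,6S)-4,10-dibromo-1,5,5,9-tetramethylspiro[5.5]undeca-1,9-dien-3-one | CC1=CC(=O)[C@@H](Br)C(C)(C)[C@]12CCC(C)=C(Br)C2 | intermediate
17 | (3S,4S,6S)-4,10-dibromo-1,5,5,9-tetramethylspiro[5.5]undeca-1,9-dien-3-ol | CC1=C[C@H](O)[C@@H](Br)C(C)(C)[C@]12CCC(C)=C(Br)C2 | target

**Totals**
Total step count: 9. Longest linear sequence: 9 steps (1 to 17).

**Steps most likely to fail**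

Step 4 (proposed new method). The congested dienamine may fail to add to the enone, may add through C2, or may add with poor enantiofacial control. Fallback with known chemistry, setting out from 5: deprotonation with KH in THF should give the potassium dienolate, which adds through its α-carbon to 3-(trimethylsilyl)but-3-en-2-one (an α-silyl vinyl ketone that does not polymerise under aprotic enolate conditions) to give the racemic α-silyl keto aldehyde F1. KOH in MeOH then removes silicon and closes ring B by aldol condensation to the racemic spiro enone ketal F2. Preparative chromatography on a chiral stationary phase separates 9 from its (6S)-enantiomer F3, and the route is rejoined at 9.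

Step 7. The elimination may take a C8 or methyl hydrogen (allylic bromide or exocyclic alkene), or chloride may replace the tertiary hydroxyl. Fallback, setting out from 11: deprotonation at the more acidic bromine-bearing carbon with LiHMDS (THF, −78 °C) and bromination with NBS should give the gem-dibromo ketone F4. MeMgBr–CeCl3 addition then gives the dibromo carbinol F5. CrCl2 in THF effects reductive β-elimination of one bromine and the hydroxyl, which can only form the C9=C10 alkene that keeps the second bromine. This returns to 13, which the aqueous acid of step 7 converts into 14.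

Step 9. Reagent control may not override the substrate's own preference for hydride delivery that leaves hydroxyl cis to bromine, so the cis-bromohydrin could dominate. Fallback, setting out from 16: substrate-controlled Luche reduction (NaBH4, CeCl3, MeOH, −78 °C) should give the cis-bromohydrin F6. Mitsunobu inversion at C3 (Ph3P, diisopropyl azodicarboxylate, 4-nitrobenzoic acid, toluene) gives the (3S) 4-nitrobenzoate F7, since the cis bromine cannot participate. Cleavage with i-Bu2AlH in CH2Cl2 at −78 °C, which avoids a free alkoxide that could close to the epoxide, returns to 17.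

**Further compounds**
F1 | step 4 | racemic 7,9,9-trimethyl-8-[3-oxo-2-(trimethylsilyl)butyl]-1,4-dioxaspiro[4.5]dec-6-ene-8-carbaldehyde | CC1=CC2(OCCO2)CC(C)(C)C1(C=O)CC([Si](C)(C)C)C(C)=O
F2 | step 4 | racemic 3,3-(ethylenedioxy)-1,5,5-trimethylspiro[5.5]undeca-1,10-dien-9-one | CC1=CC2(OCCO2)CC(C)(C)C13CCC(=O)C=C3
F3 | step 4 | (6S)-3,3-(ethylenedioxy)-1,5,5-trimethylspiro[5.5]undeca-1,10-dien-9-one | CC1=CC2(OCCO2)CC(C)(C)[C@@]13CCC(=O)C=C3
F4 | step 7 | (6R)-10,10-dibromo-3,3-(ethylenedioxy)-1,5,5-trimethylspiro[5.5]undec-1-en-9-one | CC1=CC2(OCCO2)CC(C)(C)[C@]13CCC(=O)C(Br)(Br)C3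
F5 | step 7 | (6R)-10,10-dibromo-3,3-(ethylenedioxy)-1,5,5,9-tetramethylspiro[5.5]undec-1-en-9-ol | CC1=CC2(OCCO2)CC(C)(C)[C@]13CCC(C)(O)C(Br)(Br)C3
F6 | step 9 | (3R,4S,6S)-4,10-dibromo-1,5,5,9-tetramethylspiro[5.5]undeca-1,9-dien-3-ol | CC1=C[C@@H](O)[C@@H](Br)C(C)(C)[C@]12CCC(C)=C(Br)C2
F7 | step 9 | (3S,4S,6S)-4,10-dibromo-1,5,5,9-tetramethylspiro[5.5]undeca-1,9-dien-3-yl 4-nitrobenzoate | CC1=C[C@H](OC(=O)c3ccc(cc3)[N+](=O)[O-])[C@@H](Br)C(C)(C)[C@]12CCC(C)=C(Br)C2
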